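## Retrosynthetic overview
1. Target 12 comes from hydrolytic opening of the tetracyclic enol-lactone 11. The lactone masks both the CO2H and the 2-hydroxyindole and blocks oxidative decarboxylation until the last step.
2. The lactone C(indole-2)–O bond comes from a carboxylate-directed dehydrogenative C–H lactonisation of the 3-(indol-3-yl)pyrrole-2-carboxylic acid 9. This is the bold key step: the oxindole oxygen is the acid's own oxygen and is installed last.
3. The two indoles are told apart electronically. Boc stays on the indole that must not be oxidised, and Cbz leaves the other indole together with the benzyl ester.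
4. The pyrrole is built de novo rather than by Suzuki couplings on a dihalopyrrole. A Ag-azomethine ylide [3+2] of glycinate imine 4 with nitrovinylindole 6 is followed by a one-equivalent oxidation with loss of HNO2.
5. Ring order: both indoles are purchased, then pyrrolidine, pyrrole, pyranone (lactone), and finally the lactone is opened.

Assumption: the target SMILES (2-hydroxyindole tautomer) has no stereocentre. C3 of the oxindole tautomer is configurationally labile, so no enantiocontrol is needed or possible.

## Route

**Step 1**
Reactants: 1, 5-hydroxy-1H-indole-3-carbaldehyde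
Product: 2, tert-butyl 5-[(tert-butoxycarbonyl)oxy]-3-formylindole-1-carboxylate
Conditions: Boc2O (2.3 equiv), DMAP (10 mol %), Et3N, MeCN, 0 °C → rt
Reagents that add atoms: di-tert-butyl dicarbonate, CC(C)(C)OC(=O)OC(=O)OC(C)(C)C
Why: DMAP-catalysed acylation of the phenol OH and indole NH; N-Boc makes the vinylogous formamide behave as a true aldehyde and deactivates this indole toward the later oxidation.

**Step 2**
Reactants: 2; 3, glycine benzyl ester hydrochloride
Product: 4, benzyl (E)-N-{[1-Boc-5-(Boc-oxy)indol-3-yl]methylidene}glycinate
Conditions: Et3N (1.1 equiv), MgSO4, CH2Cl2, rt, 12 h; filter, water wash, use crude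
Reagents that add atoms: none beyond reactant 3 (free base NCC(=O)OCc1ccccc1)
Why: Schiff-base condensation, which at rt is much faster than aminolysis of the hindered tert-butyl carbonate or carbamate.

**Step 3**
Reactants: 5, (E)-3-(2-nitrovinyl)-1H-indole
Product: 6, benzyl 3-[(E)-2-nitroethenyl]indole-1-carboxylate
Conditions: CbzCl (1.2 equiv), Et3N, DMAP (10 mol %), CH2Cl2, 0 °C → rt
Reagents that add atoms: benzyl chloroformate, O=C(Cl)OCc1ccccc1
Why: N-acylation of the acidic indole NH switches off the push–pull donation, giving a more electrophilic nitroalkene, and Cbz is chosen to leave with the benzyl ester in step 6.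

**Step 4**
Reactants: 4; 6
Product: 7, benzyl 5-[1-Boc-5-(Boc-oxy)indol-3-yl]-3-(1-Cbz-indol-3-yl)-4-nitropyrrolidine-2-carboxylate. It is racemic, with the endo isomer major (2,5-cis, 3,4-trans, 4,5-cis), and the endo/exo mixture is used as such.
Conditions: AgOAc (10 mol %), Et3N (20 mol %), THF, rt, dark
Reagents that add atoms: none beyond reactants
Why: Metallo-azomethine ylide 1,3-dipolar cycloaddition (Michael then Mannich), in which the glycinate α-carbon attacks the indolyl-bearing β-carbon to fix the 2-CO2Bn/3-indolyl/4-NO2/5-aryl pattern; the four stereocentres are irrelevant because all are erased in step 5.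

**Step 5**
Reactants: 7
Product: 8, benzyl 5-[1-Boc-5-(Boc-oxy)indol-3-yl]-3-(1-Cbz-indol-3-yl)-1H-pyrrole-2-carboxylate
Conditions: NCS (1.0 equiv), CH2Cl2, 0 °C, 30 min; then DBU (3.5 equiv), 0 °C → rt; NaHCO3 work-up (remove nitrite before any acid contact)
Reagents that add atoms: none (Cl leaves again as chloride)
Why: N-chlorination/dehydrochlorination gives the 1-pyrroline, which loses nitrite by E1cB and tautomerises as in the final stage of a Barton–Zard synthesis; a single oxidising equivalent prevents 4-nitropyrrole formation, and Cl transfer to the nitronate carbon would converge on the same product.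

**Step 6**
Reactants: 8
Product: 9, 5-[1-Boc-5-(Boc-oxy)indol-3-yl]-3-(1H-indol-3-yl)-1H-pyrrole-2-carboxylic acid
Conditions: H2 (1 atm), 10 % Pd/C, EtOAc/EtOH, rt; filter under Ar, use directly
Reagents that add atoms: none
Why: Hydrogenolysis cleaves the benzyl ester and the N-Cbz (the carbamic acid loses CO2) in one operation, both Boc groups survive, and only the indole next to the acid becomes NH-free and electron-rich.

**Step 7 (key step)**
Reactants: 9
Product: 10, Boc-protected lactone. It is a 3,4-pyrrolo-fused pyrano[2,3-b]indol-2(9H)-one, with C=O on pyrrole C2, ring O on indole C2, and the 1-Boc-5-(Boc-oxy)indol-3-yl group on the pyrrole α-carbon.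
Conditions: PhI(OAc)2 (1.05 equiv), 2,6-lutidine (2.5 equiv), CH2Cl2, −40 → 0 °C, Ar, dark
Reagents that add atoms: none (the new C–O oxygen is the carboxyl oxygen)
Why: Proposed new method: ligand exchange puts I(III) on the carboxylate, it attacks the nucleophilic C3 of the only unprotected indole, the resulting indoleninium is captured at C2 by the carboxylate in a 6-membered closure, and loss of PhI and H+ rearomatises; the closest known reaction types are Pb(OAc)4 or PIFA oxidative lactonisation of 3-arylpyrrole-2-carboxylic acids (lamellarin-type lactones) and C2 trapping of 3-substituted indoles via 3-haloindolenines, and stray C2-acetoxylation would still converge on 12 in step 9.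

**Step 8**
Reactants: 10
Product: 11, the free lactone (same tetracycle carrying a 5-hydroxy-1H-indol-3-yl group), a storable pro-form of the target
Conditions: TFA/CH2Cl2 (1:3), anisole (10 equiv), 0 °C → rt, Ar
Reagents that add atoms: none
Why: Acidolysis removes both the O-Boc and N-Boc groups with anisole scavenging t-Bu+, while the acid is tied up as the lactone and so cannot undergo TFA-induced pyrrole protodecarboxylation.

**Step 9**
Reactants: 11
Product: 12, violaceinic acid, 5-(5-hydroxy-1H-indol-3-yl)-3-(2-hydroxy-1H-indol-3-yl)-1H-pyrrole-2-carboxylic acid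
Conditions: LiOH (4 equiv), degassed THF/H2O (2:1), 0 °C, 30 min, Ar, dark; degassed aq citric acid to pH ≈ 4 at 0 °C; extract with degassed EtOAc; store at −80 °C under Ar
Reagents that add atoms: water/hydroxide, O (as LiOH, [Li+].[OH-])
Why: Saponification of an activated enol (2-acyloxyindole) ester by acyl–O cleavage releases the carboxylate and the oxindole enolate together, the open form is favoured because of oxindole amide stabilisation, and excluding O2 suppresses oxidative decarboxylation to violacein.

## Compound list
| No. | Name | SMILES | Role |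
|---|---|---|---|
| 1 | 5-hydroxy-1H-indole-3-carbaldehyde | O=Cc1c[nH]c2ccc(O)cc12 | starting material |
| 2 | N,O-bis-Boc aldehyde | O=Cc1cn(C(=O)OC(C)(C)C)c2ccc(OC(=O)OC(C)(C)C)cc12 | intermediate |
| 3 | glycine benzyl ester hydrochloride | Cl.NCC(=O)OCc1ccccc1 | starting material |
| 4 | (E)-glycinate imine | O=C(OCc1ccccc1)C/N=C/c1cn(C(=O)OC(C)(C)C)c2ccc(OC(=O)OC(C)(C)C)cc12 | intermediate |
| 5 | (E)-3-(2-nitrovinyl)-1H-indole | O=[N+]([O-])/C=C/c1c[nH]c2ccccc12 | starting material |
| 6 | N-Cbz-(E)-3-(2-nitrovinyl)indole | O=[N+]([O-])/C=C/c1cn(C(=O)OCc2ccccc2)c2ccccc12 | intermediate |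
| 7 | 4-nitropyrrolidine cycloadduct (racemic; relative configuration of major endo isomer shown) | O=C(OCc1ccccc1)[C@@H]1N[C@H](c2cn(C(=O)OC(C)(C)C)c3ccc(OC(=O)OC(C)(C)C)cc23)[C@H]([N+](=O)[O-])[C@H]1c1cn(C(=O)OCc2ccccc2)c2ccccc12 | intermediate |
| 8 | fully protected pyrrole benzyl ester | O=C(OCc1ccccc1)c1[nH]c(-c2cn(C(=O)OC(C)(C)C)c3ccc(OC(=O)OC(C)(C)C)cc23)cc1-c1cn(C(=O)OCc2ccccc2)c2ccccc12 | intermediate |
| 9 | pyrrole-2-carboxylic acid with NH-free 3-indolyl | O=C(O)c1[nH]c(-c2cn(C(=O)OC(C)(C)C)c3ccc(OC(=O)OC(C)(C)C)cc23)cc1-c1c[nH]c2ccccc12 | intermediate |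
| 10 | bis-Boc lactone | O=C1Oc2[nH]c3ccccc3c2-c2cc(-c3cn(C(=O)OC(C)(C)C)c4ccc(OC(=O)OC(C)(C)C)cc34)[nH]c21 | intermediate |
| 11 | free lactone | O=C1Oc2[nH]c3ccccc3c2-c2cc(-c3c[nH]c4ccc(O)cc34)[nH]c21 | intermediate |
| 12 | violaceinic acid (achiral) | O=C(O)c1[nH]c(-c2c[nH]c3ccc(O)cc23)cc1-c1c(O)[nH]c2ccccc12 | target |

## Summary
Total step count: 9.
Longest linear sequence: 8 (steps 1, 2, 4, 5, 6, 7, 8, 9 from compound 1).

Three steps most likely to fail, each with a fallback that changes the approach:

1. **Step 7, oxidative C–H lactonisation.**
   - Risks: ipso-oxidation with decarboxylation at pyrrole C2, or attack at pyrrole C4.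
   - Fallback: pre-install the handle instead of oxidising C–H. Use 2-chloro-3-[(E)-2-nitrovinyl]indole, made by Henry condensation of commercial 2-chloroindole-3-carbaldehyde with MeNO2. Switch to allyl ester and N-Alloc so that Pd(0) deallylation spares the C–Cl bond. Close the same lactone 10 by Cu(I)-catalysed intramolecular Ullmann-type C–O coupling.
2. **Step 5, aromatisation.**
   - Risks: retro-Mannich cleavage, or stalling at a nitroenamine or 4-nitropyrrole.
   - Fallback: make the step redox-neutral. Use the 1-bromo-1-nitroalkene analogue of 6, from N-Cbz-indole-3-carbaldehyde and bromonitromethane. Its cycloadduct then loses HBr and HNO2 with DBU alone, with no oxidant.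
3. **Step 9, release and isolation of 12.**
   - Risk: aerobic oxidative decarboxylation of the polyanion to violacein.
   - Fallback: avoid basic aqueous release. Open lactone 10 with BnOH (cat. DMAP) to give the benzyl ester and oxindole, remove the Boc groups with TFA, and free the acid last by neutral hydrogenolysis (H2, Pd/C) under reducing, O2-free conditions.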